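Begin from the symmetric charge, one E for one Q, and measure this flask from there.

Q 0.0010 M; E 1.05 mM; time 30 s

1. J.E and L together at 30 s, in percent of the Q charged
2. the change that raises the amount of J.E and L together at 30 s, in percent of the Q charged most ("none" if none brings more than 2 percentage points) (midnight / dawn / autumn / noon / none)
3. amount of J.E and L together at 30 s, in percent of the Q charged, after midnight

- midnight: doubling the solubility in step 3, all else as stated
- dawn: doubling the solubility in step 1, all else as stated
- autumn: doubling the amount of E, all else as stated
- noon: doubling the dissolution coefficient of step 3, all else as stated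

    Q ⇌ J, rate k1*(cs1 - [J]) while solid is left; crystals form when [J] > cs1 (cs1 = 0.53 mM, k1 = 2.47 s⁻¹)
    J + E → J.E (k2 = 1090 M⁻¹ s⁻¹)
    L ⇌ J.E, rate k3*(cs3 - [J.E]) while solid is left; crystals form when [J.E] > cs3 (cs3 = 0.074 mM, k3 = 1.71 s⁻¹)
    J.E ⇌ G (K4 = 2.1, k4 = 0.0394 s⁻¹)

Q dissolves to J, J joins E to give J.E, J.E crystallises as L, and dissolved J.E turns into G. I took the ratio of charges first, and cE/cQ was 1.05, just above the symmetric value. The bench rule then makes Q the limiting reagent and counts its whole charge as product.

That rule treats J.E as safe once formed, and this is where I saw it stop working. While L stands beside it, cJ.E stays near the solubility 0.074 mM, and that dissolved part turns into G. The border is a product of given numbers: 0.0394 s⁻¹ times 30 s gave 1.18, so the run was not short for dissolved J.E. I therefore reckoned: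

leak share = 0.0394 s⁻¹ × 0.074 mM × 30 s / 0.0010 M = 8.75%

I called this the leak share: the G that saturated J.E forms during the run by the forward step, as a part of the Q charged.

Measured down from the rule's full charge, this put my yield at 91.2%. In this reckoning, doubling the solubility of J.E doubled the share, which put the yield after midnight at 82.5%. The other changes did not enter the reckoned share, so I expected no gain from them beyond 2 percentage points.

The forecast, made separately, gave 90%, 83.5% after midnight, and none as the best change. Its numbers differ a little from mine, and it named as the main loss “the slow leak to G from dissolved J.E held near its solubility by L”.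

The simulation gave 91.0%, 84.6% after midnight, and none as the best change, with autumn gaining 1.2 points.

In the flask, the joining of J and E did half of its turnover by 1.79 s, and at 3.00 s solid Q stood at 0% with J at 29.2%. From then until 30.0 s, while L rose from 52.2% to 83.6%, G grew from 1.96% to 7.81%, against a leak share of 8.75%. In a further flask charged with 0.0040 M of Q, the same share comes to 2.19%. G in that flask stood at 1.97%, with E at 0% of its own charge and J.E and L together at 24.3%.

Its constants were drawn at random within sensible limits.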